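**Retrosynthetic overview**

1. Target 23 comes from the bis-silyl chalcone 22 by desilylation. 22 is cut between the enone carbonyl carbon and its alpha carbon into salicylaldehyde 16 (rings A and C complete, all oxygens in place) and terminal arylalkyne 21 (ring B). A rhodium-catalysed alkyne hydroacylation joins them, forming the C(=O)–CH bond and the E alkene in one atom-economic operation.
2. Enabling feature: the free hydroxyl on C5 of ring A (the benzene ring of the chromane) is ortho to C6, the carbon that bears the enone carbonyl. At the aldehyde stage this O–C5–C6–CHO salicyl unit binds rhodium as a five-membered O,C-chelate, which allows formyl C–H activation and blocks decarbonylation.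
3. 16 comes from chroman-5-ol 14 by ortho-formylation at C6; 14 from bromochromane 11 (C5–Br to C5–OH); 11 from tertiary alcohol 10 by intramolecular aryl C–O coupling that closes ring C (the pyran). The two ortho bromines of 10 are equivalent, so the closure needs no regiocontrol.
4. The C3 stereocentre is set by Evans alkylation of the (R)-4-benzyloxazolidinone imide of 5-methylhex-4-enoic acid with 2,6-dibromo-4-methoxybenzyl bromide; the acyl carbon then becomes C2 by double methyl addition.
5. Ring order: rings A and B are bought (1 and 17), ring C is formed in step 6, and no ring is formed in the key step. 21 comes from 17 by silylation and Corey–Fuchs homologation.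

Key step: step 12

Remark on the chemistry: 3,5-dibromo-4-methylanisole (1) and 5-methylhex-4-enoic acid (3) are taken as catalogue compounds; otherwise 1 follows from 3,5-dibromo-4-methylphenol by O-methylation and 3 from 2-methylbut-3-en-2-ol by Johnson–Claisen rearrangement and saponification.

**Route**

Step 1
Reactants: 1 3,5-dibromo-4-methylanisole
Product: 2 2,6-dibromo-4-methoxybenzyl bromide
Conditions: NBS (1.05 equiv), AIBN (5 mol%), PhCF3, 85 °C
Reagents that add atoms: N-bromosuccinimide, O=C1CCC(=O)N1Br
Why: Wohl–Ziegler radical bromination is confined to the only benzylic C–H bonds, and the non-polar medium together with the two ring bromines should suppress electrophilic bromination of the anisole ring.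

Step 2
Reactants: 3 5-methylhex-4-enoic acid; 4 (R)-4-benzyloxazolidin-2-one
Product: 6 (R)-4-benzyl-3-(5-methylhex-4-enoyl)oxazolidin-2-one, via mixed pivalic anhydride 5 (not isolated)
Conditions: t-BuCOCl, Et3N, THF, −20 °C; then LiCl, 4, −20 °C → rt
Reagents that add atoms: none
Why: N-acylation of an Evans oxazolidinone through the mixed pivalic anhydride (LiCl/Et3N protocol) should be clean because the hindered pivaloyl carbonyl directs attack to the 5-methylhex-4-enoyl carbonyl, and the auxiliary stereocentre is not touched.

Step 3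
Reactants: 6 (R)-4-benzyl-3-(5-methylhex-4-enoyl)oxazolidin-2-one; 2 2,6-dibromo-4-methoxybenzyl bromide
Product: 8 (R)-4-benzyl-3-[(S)-2-(2,6-dibromo-4-methoxybenzyl)-5-methylhex-4-enoyl]oxazolidin-2-one, via sodium Z-enolate 7 (not isolated)
Conditions: NaN(SiMe3)2 (1.1 equiv), THF, −78 °C; then 2 (1.3 equiv), −78 → −20 °C
Reagents that add atoms: none
Why: Evans asymmetric alkylation, in which the chelated sodium Z-enolate 7 is attacked by the reactive benzylic bromide on the face away from the C4 benzyl group of the (R)-auxiliary, should set the new alpha stereocentre as S (the later C3 of the chromane), while the aryl bromines are inert to the enolate.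

Step 4
Reactants: 8 (R)-4-benzyl-3-[(S)-2-(2,6-dibromo-4-methoxybenzyl)-5-methylhex-4-enoyl]oxazolidin-2-one
Product: 9 methyl (S)-2-(2,6-dibromo-4-methoxybenzyl)-5-methylhex-4-enoate
Conditions: MeMgBr (1.5 equiv) added to MeOH at 0 °C (gives MeOMgBr), then 8 in THF, 0 °C → rt
Reagents that add atoms: methanol (delivered as MeOMgBr), CO
Why: Transesterification of the N-acyloxazolidinone with bromomagnesium methoxide, in which magnesium chelation between the two imide carbonyls activates the exocyclic one, should release the methyl ester without epimerisation of the alpha stereocentre and return the auxiliary 4.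

Step 5
Reactants: 9 methyl (S)-2-(2,6-dibromo-4-methoxybenzyl)-5-methylhex-4-enoate
Product: 10 (S)-3-(2,6-dibromo-4-methoxybenzyl)-2,6-dimethylhept-5-en-2-ol
Conditions: MeMgBr (4 equiv), anhydrous CeCl3 (4 equiv), THF, −78 → 0 °C; aq NH4Cl
Reagents that add atoms: methylmagnesium bromide, C[Mg]Br
Why: Double addition of the weakly basic cerium-modified methyl Grignard reagent to the ester builds the gem-dimethyl carbinol (later C2), avoids enolisation of the intermediate methyl ketone so that the adjacent stereocentre should keep its configuration, and leaves the aryl bromides alone.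

Step 6
Reactants: 10 (S)-3-(2,6-dibromo-4-methoxybenzyl)-2,6-dimethylhept-5-en-2-ol
Product: 11 (S)-5-bromo-7-methoxy-2,2-dimethyl-3-(3-methylbut-2-en-1-yl)chromane
Conditions: Pd(OAc)2 (5 mol%), 2-(di-tert-butylphosphino)-1,1'-binaphthyl (6 mol%), Cs2CO3 (1.5 equiv), toluene, 65 °C
Reagents that add atoms: none
Why: Intramolecular Buchwald–Hartwig etherification (oxidative addition of zerovalent palladium into C–Br, alkoxide binding, C–O reductive elimination) closes the six-membered pyran ring; the two bromines are interchanged by rotation about the aryl–CH2 bond so either gives the same chromane, the tertiary alkoxide has no carbinol hydrogen for beta-hydride elimination, and the bulky phosphine and mild temperature are chosen so that C–O reductive elimination should outrun carbopalladation of the trisubstituted prenyl alkene.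

Step 7
Reactants: 11 (S)-5-bromo-7-methoxy-2,2-dimethyl-3-(3-methylbut-2-en-1-yl)chromane
Product: 14 (S)-7-methoxy-2,2-dimethyl-3-(3-methylbut-2-en-1-yl)chroman-5-ol, via aryllithium 12 (not isolated), via dimethyl arylboronate 13 (not isolated)
Conditions: n-BuLi (1.1 equiv), THF, −78 °C; B(OMe)3, −78 °C → rt; then 30% H2O2, aq NaOH, 0 °C
Reagents that add atoms: hydrogen peroxide, OO
Why: Bromine–lithium exchange is faster than any ring deprotonation at −78 °C, and borylation followed by alkaline peroxide oxidation of the aryl boronate (1,2-aryl shift from boron to oxygen) should turn C5–Br into C5–OH without touching the prenyl alkene or the stereocentre.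

Step 8
Reactants: 14 (S)-7-methoxy-2,2-dimethyl-3-(3-methylbut-2-en-1-yl)chroman-5-ol
Product: 16 (S)-5-hydroxy-7-methoxy-2,2-dimethyl-3-(3-methylbut-2-en-1-yl)chromane-6-carbaldehyde, via salicyl alcohol 15 (not isolated)
Conditions: MgCl2 (2 equiv), Et3N (4 equiv), (CH2O)n (6 equiv), MeCN, reflux
Reagents that add atoms: paraformaldehyde (as formaldehyde), C=O
Why: Magnesium-mediated ortho-formylation of a phenol (Casnati–Skattebøl type) delivers formaldehyde from the magnesium phenoxide only to the ortho position, here C6 because the other ortho carbon C4a is substituted, and a second equivalent of formaldehyde should oxidise the hydroxymethyl intermediate 15 to the aldehyde by hydride transfer.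

Step 9
Reactants: 17 2,4-dihydroxybenzaldehyde
Product: 18 2,4-bis(tert-butyldimethylsilyloxy)benzaldehyde
Conditions: TBSCl (2.5 equiv), imidazole (5 equiv), DMF, rt
Reagents that add atoms: tert-butyldimethylsilyl chloride, CC(C)(C)[Si](C)(C)Cl
Why: Standard silylation of both phenols (Corey protocol) masks in particular the ortho hydroxyl, which would otherwise cyclise onto the alkyne to a benzofuran under rhodium catalysis.

Step 10
Reactants: 18 2,4-bis(tert-butyldimethylsilyloxy)benzaldehyde
Product: 19 1-(2,2-dibromovinyl)-2,4-bis(tert-butyldimethylsilyloxy)benzene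
Conditions: CBr4 (2 equiv), PPh3 (2 equiv), Zn (2 equiv), CH2Cl2, rt (reagent pre-formed); then 18, rt
Reagents that add atoms: carbon tetrabromide, BrC(Br)(Br)Br
Why: Corey–Fuchs dibromo-olefination with the zinc-modified reagent runs under neutral conditions through an oxaphosphetane rather than a free alkoxide, so the ortho silyl ether should neither migrate nor be cleaved.

Step 11
Reactants: 19 1-(2,2-dibromovinyl)-2,4-bis(tert-butyldimethylsilyloxy)benzene
Product: 21 1-ethynyl-2,4-bis(tert-butyldimethylsilyloxy)benzene, via lithium acetylide 20 (not isolated)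
Conditions: n-BuLi (2.2 equiv), THF, −78 → −20 °C; aq NH4Cl
Reagents that add atoms: none
Why: Second stage of the Corey–Fuchs alkyne synthesis, in which bromine–lithium exchange, Fritsch–Buttenberg–Wiechell rearrangement of the carbenoid and deprotonation give the lithium acetylide 20 that is protonated on quench, with aryl silyl ethers that should tolerate n-BuLi at low temperature.

Step 12
Reactants: 16 (S)-5-hydroxy-7-methoxy-2,2-dimethyl-3-(3-methylbut-2-en-1-yl)chromane-6-carbaldehyde; 21 1-ethynyl-2,4-bis(tert-butyldimethylsilyloxy)benzene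
Product: 22 (E)-3-[2,4-bis(tert-butyldimethylsilyloxy)phenyl]-1-[(S)-5-hydroxy-7-methoxy-2,2-dimethyl-3-(3-methylbut-2-en-1-yl)chroman-6-yl]prop-2-en-1-one
Conditions: [RhCl(cod)]2 (2.5 mol%), Fe(C5H4PPh2)2 (dppf, 5 mol%), Na2CO3 (10 mol%), 21 (1.3 equiv), toluene, 100 °C
Reagents that add atoms: none
Why: The phenoxide of 16 binds monovalent rhodium and the formyl C–H adds oxidatively to give a five-membered acyl(hydrido)rhodium phenoxide chelate (trivalent rhodium) that resists decarbonylation; syn insertion of the alkyne into Rh–H with rhodium on the terminal carbon and C–C reductive elimination then deliver the enone and return the catalyst. The closest known reaction type is the chelation-assisted rhodium-catalysed intermolecular hydroacylation of alkynes with salicylaldehydes under the same [RhCl(cod)]2/Fe(C5H4PPh2)2/Na2CO3 system, which gives 2-alkenoylphenols. No ring is closed and no stereocentre is formed; the E geometry follows from syn addition of H and acyl across the triple bond, and the remote C3 stereocentre is not involved. The step needs linear regioselectivity (acyl to the terminal alkyne carbon, not the branched 1,1-disubstituted enone), which the bulky ortho-silyloxyaryl group should secure by keeping the chelated acyl-rhodium unit at the unhindered terminus. It also needs chemoselectivity over the trisubstituted prenyl alkene, which should not insert into Rh–H at a useful rate, and over oxa-Michael closure to the flavanone, which the catalytic amount of weak base in an aprotic medium should hold back. The silyl ethers keep the ortho-alkynylphenol from cycloisomerising and are carried through unchanged.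

Step 13
Reactants: 22 (E)-3-[2,4-bis(tert-butyldimethylsilyloxy)phenyl]-1-[(S)-5-hydroxy-7-methoxy-2,2-dimethyl-3-(3-methylbut-2-en-1-yl)chroman-6-yl]prop-2-en-1-one
Product: 23 (E)-3-(2,4-dihydroxyphenyl)-1-[(S)-5-hydroxy-7-methoxy-2,2-dimethyl-3-(3-methylbut-2-en-1-yl)chroman-6-yl]prop-2-en-1-one
Conditions: Bu4NF (2.4 equiv), AcOH (2.4 equiv), THF, 0 °C
Reagents that add atoms: none
Why: Fluoride-mediated cleavage of the two aryl silyl ethers at 0 °C with an acetic acid buffer keeps the medium near neutral, so the ortho-hydroxyenone should neither close to the flavanone nor lose its E geometry, while the prenyl alkene and the stereocentre are not involved.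

**Compound list**

1 | 3,5-dibromo-4-methylanisole | COc1cc(Br)c(C)c(Br)c1 | starting material
2 | 2,6-dibromo-4-methoxybenzyl bromide | COc1cc(Br)c(CBr)c(Br)c1 | intermediate
3 | 5-methylhex-4-enoic acid | CC(C)=CCCC(=O)O | starting material
4 | (R)-4-benzyloxazolidin-2-one | O=C1N[C@H](Cc2ccccc2)CO1 | starting material
5 | 5-methylhex-4-enoic pivalic anhydride | CC(C)=CCCC(=O)OC(=O)C(C)(C)C | intermediate
6 | (R)-4-benzyl-3-(5-methylhex-4-enoyl)oxazolidin-2-one | CC(C)=CCCC(=O)N1[C@H](Cc2ccccc2)COC1=O | intermediate
7 | sodium Z-enolate of 6 | CC(C)=CC/C=C(\[O-])N1[C@H](Cc2ccccc2)COC1=O.[Na+] | intermediate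
8 | (R)-4-benzyl-3-[(S)-2-(2,6-dibromo-4-methoxybenzyl)-5-methylhex-4-enoyl]oxazolidin-2-one | CC(C)=CC[C@@H](Cc1c(Br)cc(OC)cc1Br)C(=O)N1[C@H](Cc2ccccc2)COC1=O | intermediate
9 | methyl (S)-2-(2,6-dibromo-4-methoxybenzyl)-5-methylhex-4-enoate | COC(=O)[C@H](Cc1c(Br)cc(OC)cc1Br)CC=C(C)C | intermediate
10 | (S)-3-(2,6-dibromo-4-methoxybenzyl)-2,6-dimethylhept-5-en-2-ol | CC(C)(O)[C@H](Cc1c(Br)cc(OC)cc1Br)CC=C(C)C | intermediate
11 | (S)-5-bromo-7-methoxy-2,2-dimethyl-3-(3-methylbut-2-en-1-yl)chromane | COc1cc2c(c(Br)c1)C[C@H](CC=C(C)C)C(C)(C)O2 | intermediate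
12 | (S)-5-lithio-7-methoxy-2,2-dimethyl-3-(3-methylbut-2-en-1-yl)chromane | COc1cc2c(c([Li])c1)C[C@H](CC=C(C)C)C(C)(C)O2 | intermediate
13 | dimethyl [(S)-7-methoxy-2,2-dimethyl-3-(3-methylbut-2-en-1-yl)chroman-5-yl]boronate | COc1cc2c(c(B(OC)OC)c1)C[C@H](CC=C(C)C)C(C)(C)O2 | intermediate
14 | (S)-7-methoxy-2,2-dimethyl-3-(3-methylbut-2-en-1-yl)chroman-5-ol | COc1cc2c(c(O)c1)C[C@H](CC=C(C)C)C(C)(C)O2 | intermediate
15 | (S)-6-(hydroxymethyl)-7-methoxy-2,2-dimethyl-3-(3-methylbut-2-en-1-yl)chroman-5-ol | COc1cc2c(c(O)c1CO)C[C@H](CC=C(C)C)C(C)(C)O2 | intermediate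
16 | (S)-5-hydroxy-7-methoxy-2,2-dimethyl-3-(3-methylbut-2-en-1-yl)chromane-6-carbaldehyde | COc1cc2c(c(O)c1C=O)C[C@H](CC=C(C)C)C(C)(C)O2 | intermediate
17 | 2,4-dihydroxybenzaldehyde | O=Cc1ccc(O)cc1O | starting material
18 | 2,4-bis(tert-butyldimethylsilyloxy)benzaldehyde | O=Cc1ccc(O[Si](C)(C)C(C)(C)C)cc1O[Si](C)(C)C(C)(C)C | intermediate
19 | 1-(2,2-dibromovinyl)-2,4-bis(tert-butyldimethylsilyloxy)benzene | BrC(Br)=Cc1ccc(O[Si](C)(C)C(C)(C)C)cc1O[Si](C)(C)C(C)(C)C | intermediate
20 | lithium [2,4-bis(tert-butyldimethylsilyloxy)phenyl]acetylide | [Li]C#Cc1ccc(O[Si](C)(C)C(C)(C)C)cc1O[Si](C)(C)C(C)(C)C | intermediate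
21 | 1-ethynyl-2,4-bis(tert-butyldimethylsilyloxy)benzene | C#Cc1ccc(O[Si](C)(C)C(C)(C)C)cc1O[Si](C)(C)C(C)(C)C | intermediate
22 | (E)-3-[2,4-bis(tert-butyldimethylsilyloxy)phenyl]-1-[(S)-5-hydroxy-7-methoxy-2,2-dimethyl-3-(3-methylbut-2-en-1-yl)chroman-6-yl]prop-2-en-1-one | COc1cc2c(c(O)c1C(=O)/C=C/c1ccc(O[Si](C)(C)C(C)(C)C)cc1O[Si](C)(C)C(C)(C)C)C[C@H](CC=C(C)C)C(C)(C)O2 | intermediate
23 | (E)-3-(2,4-dihydroxyphenyl)-1-[(S)-5-hydroxy-7-methoxy-2,2-dimethyl-3-(3-methylbut-2-en-1-yl)chroman-6-yl]prop-2-en-1-one | COc1cc2c(c(O)c1C(=O)/C=C/c1ccc(O)cc1O)C[C@H](CC=C(C)C)C(C)(C)O2 | target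

**Count**

Total steps: 13. Longest linear sequence: 9 steps (steps 2, 3, 4, 5, 6, 7, 8, 12, 13; the branch through step 1 is equally long).

**Steps most likely to fail**

1. Step 12. The alkyne may insert with rhodium on the internal carbon and give the branched enone, or the arylalkyne may oligomerise, or the acyl rhodium may decarbonylate before insertion. The fallback sets out from 21 and 16 and returns at 22. Hydrozirconation of 21 with Cp2Zr(H)Cl (CH2Cl2, rt) should place zirconium on the terminal carbon by syn addition and give the (E)-alkenylzirconocene chloride F1. Transmetalation with Me2Zn (toluene, −65 °C) gives the (E)-alkenyl(methyl)zinc F2, which adds to 16 (one further equivalent of Me2Zn first turns the phenol into its zinc phenoxide) to give the allylic alcohol F3 as a mixture of carbinol epimers. MnO2 in CH2Cl2 then oxidises this benzylic and allylic alcohol to 22. The same C–C bond is made, with regiochemistry and E geometry fixed by the hydrozirconation.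

2. Step 6. The arylpalladium bromide may add to the prenyl alkene (6-exo carbopalladation to a tetralin) faster than the hindered tertiary alkoxide couples, or slow coupling may end in reductive loss of bromine. The fallback sets out from 10 and returns at 11. LiN(i-Pr)2 (2.2 equiv, THF, −78 → 0 °C) first forms the lithium alkoxide and then removes a ring proton between Br and OMe; loss of LiBr gives the aryne alkoxide F4. The alkoxide adds in a 6-exo sense to the aryne carbon that carried bromine, which is also the carbon remote from OMe and thus the normal site of attack on a 3-alkoxyaryne. Protonation of the aryl anion gives 11 without any aryl–metal species that can add to the alkene.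

3. Step 8. The very electron-rich ring may condense further with formaldehyde (diarylmethane formation), or the hydride transfer from the hydroxymethyl stage may stall. The fallback sets out from 14 and returns at 16. PhB(OH)2, paraformaldehyde and catalytic propionic acid in toluene at reflux with removal of water (Nagata ortho-hydroxymethylation) should give the 2-phenyl-4H-1,3,2-benzodioxaborine F5, in which boron ties one formaldehyde unit to C6. Exchange with propane-1,3-diol releases the salicyl alcohol 15, isolated in this variant, and MnO2 in CH2Cl2 oxidises it to 16.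

Further compounds
F1 | step 12 | (E)-{2-[2,4-bis(tert-butyldimethylsilyloxy)phenyl]vinyl}zirconocene chloride | Cl[Zr](C1C=CC=C1)(C1C=CC=C1)/C=C/c1ccc(O[Si](C)(C)C(C)(C)C)cc1O[Si](C)(C)C(C)(C)C
F2 | step 12 | (E)-{2-[2,4-bis(tert-butyldimethylsilyloxy)phenyl]vinyl}(methyl)zinc | C[Zn]/C=C/c1ccc(O[Si](C)(C)C(C)(C)C)cc1O[Si](C)(C)C(C)(C)C
F3 | step 12 | (E)-3-[2,4-bis(tert-butyldimethylsilyloxy)phenyl]-1-[(S)-5-hydroxy-7-methoxy-2,2-dimethyl-3-(3-methylbut-2-en-1-yl)chroman-6-yl]prop-2-en-1-ol (both carbinol epimers) | COc1cc2c(c(O)c1C(O)/C=C/c1ccc(O[Si](C)(C)C(C)(C)C)cc1O[Si](C)(C)C(C)(C)C)C[C@H](CC=C(C)C)C(C)(C)O2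
F4 | step 6 | lithium (S)-3-[(6-bromo-4-methoxy-2,3-didehydrophenyl)methyl]-2,6-dimethylhept-5-en-2-olate (aryne alkoxide) | COC1=CC(Br)=C(C[C@H](CC=C(C)C)C(C)(C)[O-])C#C1.[Li+]
F5 | step 8 | 2-phenyl-4H-1,3,2-benzodioxaborine fused at C5–C6 of (S)-7-methoxy-2,2-dimethyl-3-(3-methylbut-2-en-1-yl)chromane | COc1cc2c(c3OB(c4ccccc4)OCc13)C[C@H](CC=C(C)C)C(C)(C)O2
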